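**Retrosynthetic overview**
- Key step, last: the quinone C4–O bond is made by catalytic aerobic para-oxygenation of an ortho-allylated monophenol, so the ring stays a robust phenol through all C–C chemistry.
- The aryl–allyl bond comes from alumina-templated ortho-allylation of phenol with the C20 allylic alcohol.
- The CH2–CH2 bond next to the ring comes from alkylating the (R)-α-cyclogeranyl phenyl sulfone anion with (2E,6E)-8-bromogeranyl acetate, then reductive desulfonylation. The bromide derives from geranyl acetate by terminal allylic C–H oxygenation (a second C–O-forming step) and Appel bromination.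
- The ring and the only stereocentre come from a new enantioselective Brønsted-acid monocyclization of geranyl phenyl sulfone.
- Ring order: the cyclohexene ring is formed first (step 2); the quinone carbocycle is bought as phenol and oxidised last.

Assumption: the single stereocentre in the target SMILES is read as (R) at ring C1 (the spatial arrangement of (R)-α-ionone), and both side-chain olefins are E.

**Step 1**
Reactants: 1 geranyl bromide; 2 sodium benzenesulfinate
Product: 3 geranyl phenyl sulfone, {[(2E)-3,7-dimethylocta-2,6-dien-1-yl]sulfonyl}benzene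
Conditions: DMF, rt
Reagents that add atoms: none
Why: S-alkylation of the ambident sulfinate by the primary allylic bromide (SN2 sulfone synthesis) occurs at the unhindered carbon and keeps the E olefin.

**Step 2**
Reactants: 3 geranyl phenyl sulfone
Product: 4 (R)-α-cyclogeranyl phenyl sulfone, ({[(1R)-2,6,6-trimethylcyclohex-2-en-1-yl]methyl}sulfonyl)benzene
Conditions: chiral IDPi Brønsted acid (C2-symmetric imidodiphosphorimidate from two 3,3′-diaryl-BINOL phosphorus units, each bearing an N-SO2CF3 group; 5 mol%, antipode that gives the 1R product), (CF3)3COH–CH2Cl2, −30 °C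
Reagents that add atoms: none
Why: Proposed new method: the confined, strongly acidic chiral acid in a fluorinated alcohol protonates the terminal 6,7-olefin only in concert with attack of the 2,3-olefin through a chair-like transition state held in the chiral anion pocket (sulfonyl oxygens as hydrogen-bond anchor), which fixes the face of C2 that bonds to C7 and so sets the (R) ring stereocentre; the tertiary ring cation has no further olefin to capture it and is quenched by the catalyst anion removing the axial ring CH2 proton (kinetic E1 loss to the α-olefin, not the achiral tetrasubstituted β-isomer, which would need removal of the shielded C–H at the new stereocentre), regenerating the acid; the closest known reaction types are the racemic H2SO4/AcOH cyclization of geranyl aryl sulfones to α-cyclogeranyl sulfones and the IDPi-catalysed enantioselective protonative cyclization of hydroxyl-terminated polyenes, neither shown as an enantioselective, elimination-terminated monocyclization.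

**Step 3**
Reactants: 5 geranyl acetate
Product: 6 (2E,6E)-8-hydroxy-3,7-dimethylocta-2,6-dien-1-yl acetate
Conditions: SeO2 (10 mol%), t-BuOOH (3 equiv), salicylic acid (10 mol%), CH2Cl2, rt
Reagents that add atoms: selenium dioxide, O=[Se]=O (catalytic oxygen carrier); tert-butyl hydroperoxide, CC(C)(C)OO (terminal oxidant that restores it)
Why: Catalytic SeO2 allylic oxidation (ene reaction then [2,3]-sigmatropic shift) hydroxylates the E-methyl of the electron-rich terminal olefin to give the E-allylic alcohol, while the 2,3-olefin is deactivated by the allylic acetate.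

**Step 4**
Reactants: 6 (2E,6E)-8-hydroxy-3,7-dimethylocta-2,6-dien-1-yl acetate
Product: 7 (2E,6E)-8-bromo-3,7-dimethylocta-2,6-dien-1-yl acetate
Conditions: CBr4, PPh3, CH2Cl2, 0 °C
Reagents that add atoms: carbon tetrabromide, BrC(Br)(Br)Br
Why: Appel reaction: bromide displaces the oxyphosphonium of the primary allylic alcohol by SN2 without allylic transposition or loss of E geometry, and the acetate is inert.

**Step 5**
Reactants: 4 (R)-α-cyclogeranyl phenyl sulfone; 7 (2E,6E)-8-bromo-3,7-dimethylocta-2,6-dien-1-yl acetate
Product: 9 (2E,6E)-9-(benzenesulfonyl)-3,7-dimethyl-9-[(1R)-2,6,6-trimethylcyclohex-2-en-1-yl]nona-2,6-dien-1-yl acetate (both epimers at C9), via lithiated sulfone 8 (not isolated)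
Conditions: n-BuLi, THF, −78 °C; then 7, −78 to −20 °C
Reagents that add atoms: none
Why: Alkylation of an α-sulfonyl carbanion (Julia-type sulfone alkylation): the lithiated sulfone displaces the primary allylic bromide by SN2 at −78 °C faster than it attacks the acetate; the ring stereocentre is not deprotonated, and the new sulfone-bearing centre is removed in the next step.

**Step 6**
Reactants: 9 (2E,6E)-9-(benzenesulfonyl)-3,7-dimethyl-9-[(1R)-2,6,6-trimethylcyclohex-2-en-1-yl]nona-2,6-dien-1-yl acetate
Product: 11 (2E,6E)-3,7-dimethyl-9-[(1R)-2,6,6-trimethylcyclohex-2-en-1-yl]nona-2,6-dien-1-ol, via desulfonylated acetate 10 (not isolated)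
Conditions: 6% Na(Hg), MeOH–THF, −20 °C to rt
Reagents that add atoms: none
Why: Reductive desulfonylation with sodium amalgam (single-electron C–S cleavage, protonation by methanol) replaces the sulfonyl group by hydrogen without touching the isolated trisubstituted olefins, and the sodium methoxide formed removes the acetate in the same pot by transesterification.

**Step 7**
Reactants: 11 (2E,6E)-3,7-dimethyl-9-[(1R)-2,6,6-trimethylcyclohex-2-en-1-yl]nona-2,6-dien-1-ol; 12 phenol
Product: 13 2-[(2E,6E)-3,7-dimethyl-9-[(1R)-2,6,6-trimethylcyclohex-2-en-1-yl]nona-2,6-dien-1-yl]phenol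
Conditions: 12 (5 equiv), acidic Al2O3, ClCH2CH2Cl, 80 °C
Reagents that add atoms: none
Why: Alumina-templated ortho-allylation (surface-bound Friedel–Crafts alkylation): the phenol sits on the acidic Al2O3 surface as an aluminium phenoxide beside the activated allylic alcohol, so the primary allylic terminus bonds to the ortho carbon with the E olefin retained; no stereocentre is formed and the mild surface acidity should leave the ring olefin and its allylic stereocentre intact.

**Step 8**
Reactants: 13 2-[(2E,6E)-3,7-dimethyl-9-[(1R)-2,6,6-trimethylcyclohex-2-en-1-yl]nona-2,6-dien-1-yl]phenol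
Product: 14 2-[(2E,6E)-3,7-dimethyl-9-[(1R)-2,6,6-trimethylcyclohex-2-en-1-yl]nona-2,6-dien-1-yl]cyclohexa-2,5-diene-1,4-dione
Conditions: Co(salen) (15 mol%), O2 (1 atm), DMF, rt
Reagents that add atoms: dioxygen, O=O
Why: Salcomine-type aerobic phenol oxidation: the divalent cobalt salen complex binds O2, abstracts the phenolic hydrogen and delivers oxygen to the free para carbon of the phenoxyl radical, and the peroxy-quinol collapses to the para-quinone (new C4–O bond) without affecting the olefins or the remote stereocentre.

**Compound list**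
1 | geranyl bromide, (2E)-1-bromo-3,7-dimethylocta-2,6-diene | CC(C)=CCC/C(C)=C/CBr | starting material
2 | sodium benzenesulfinate | [Na+].[O-]S(=O)c1ccccc1 | starting material
3 | geranyl phenyl sulfone, {[(2E)-3,7-dimethylocta-2,6-dien-1-yl]sulfonyl}benzene | CC(C)=CCC/C(C)=C/CS(=O)(=O)c1ccccc1 | intermediate
4 | (R)-α-cyclogeranyl phenyl sulfone, ({[(1R)-2,6,6-trimethylcyclohex-2-en-1-yl]methyl}sulfonyl)benzene | CC1=CCCC(C)(C)[C@H]1CS(=O)(=O)c1ccccc1 | intermediate
5 | geranyl acetate, (2E)-3,7-dimethylocta-2,6-dien-1-yl acetate | CC(C)=CCC/C(C)=C/COC(C)=O | starting material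
6 | (2E,6E)-8-hydroxy-3,7-dimethylocta-2,6-dien-1-yl acetate | OC/C(C)=C/CC/C(C)=C/COC(C)=O | intermediate
7 | (2E,6E)-8-bromo-3,7-dimethylocta-2,6-dien-1-yl acetate | BrC/C(C)=C/CC/C(C)=C/COC(C)=O | intermediate
8 | lithiated sulfone, [(benzenesulfonyl)[(1R)-2,6,6-trimethylcyclohex-2-en-1-yl]methyl]lithium | CC1=CCCC(C)(C)[C@H]1C([Li])S(=O)(=O)c1ccccc1 | intermediate
9 | (2E,6E)-9-(benzenesulfonyl)-3,7-dimethyl-9-[(1R)-2,6,6-trimethylcyclohex-2-en-1-yl]nona-2,6-dien-1-yl acetate, both epimers at C9 | CC1=CCCC(C)(C)[C@H]1C(C/C(C)=C/CC/C(C)=C/COC(C)=O)S(=O)(=O)c1ccccc1 | intermediate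
10 | desulfonylated acetate, (2E,6E)-3,7-dimethyl-9-[(1R)-2,6,6-trimethylcyclohex-2-en-1-yl]nona-2,6-dien-1-yl acetate | CC1=CCCC(C)(C)[C@H]1CC/C(C)=C/CC/C(C)=C/COC(C)=O | intermediate
11 | (2E,6E)-3,7-dimethyl-9-[(1R)-2,6,6-trimethylcyclohex-2-en-1-yl]nona-2,6-dien-1-ol | CC1=CCCC(C)(C)[C@H]1CC/C(C)=C/CC/C(C)=C/CO | intermediate
12 | phenol | Oc1ccccc1 | starting material
13 | 2-[(2E,6E)-3,7-dimethyl-9-[(1R)-2,6,6-trimethylcyclohex-2-en-1-yl]nona-2,6-dien-1-yl]phenol | CC1=CCCC(C)(C)[C@H]1CC/C(C)=C/CC/C(C)=C/Cc1ccccc1O | intermediate
14 | 2-[(2E,6E)-3,7-dimethyl-9-[(1R)-2,6,6-trimethylcyclohex-2-en-1-yl]nona-2,6-dien-1-yl]cyclohexa-2,5-diene-1,4-dione | CC1=CCCC(C)(C)[C@H]1CC/C(C)=C/CC/C(C)=C/CC1=CC(=O)C=CC1=O | target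

**Totals**
Total step count: 8 (convergent).
Longest linear sequence: 6 steps (1, 2, 5, 6, 7, 8 from geranyl bromide; the branch 3, 4, 5, 6, 7, 8 from geranyl acetate is equally long).

**Three steps most likely to fail**

Step 2 (the new asymmetric monocyclization) may give low enantioselectivity, β- or exocyclic olefin isomers, or poor turnover if the sulfone binds the acid. The fallback sets out from 3: cyclise it with concentrated H2SO4 in AcOH at 0–10 °C (the known racemic, α-selective cyclization of geranyl aryl sulfones) to racemic α-cyclogeranyl phenyl sulfone F1. Then resolve the enantiomers by preparative chiral supercritical-fluid chromatography on an amylose tris(3,5-dimethylphenylcarbamate) phase and carry the (R)-enantiomer forward, coming back at 4.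

Step 7 (alumina-templated ortho-allylation) may suffer E/Z erosion at the allylic olefin, para- or bis-allylation, chroman formation, or acid-induced shift of the ring olefin. The fallback sets out from 11: convert it by Appel bromination (CBr4, PPh3, CH2Cl2, 0 °C) into (2E,6E)-1-bromo-3,7-dimethyl-9-[(1R)-2,6,6-trimethylcyclohex-2-en-1-yl]nona-2,6-diene F2. Then C-alkylate sodium phenoxide (from 12 and NaH) as a suspension in toluene at rt; the non-polar, heterogeneous medium directs the SN2 alkylation to the ortho carbon with retained geometry. This comes back at 13.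

Step 8 (aerobic para-oxygenation) may be diverted to oxidative phenol coupling or ortho-quinone formation, since a mono-ortho-alkyl phenol is a less ideal substrate than a 2,6-disubstituted one. The fallback sets out from 11 and bypasses 13: Friedel–Crafts allylation of hydroquinone (5 equiv) with 11 using BF3·OEt2 in dioxane at rt gives the hydroquinone 2-[(2E,6E)-3,7-dimethyl-9-[(1R)-2,6,6-trimethylcyclohex-2-en-1-yl]nona-2,6-dien-1-yl]benzene-1,4-diol F3. Mild oxidation with Ag2O in Et2O at rt then comes back at 14.

**Further compounds**
F1 | step 2 | racemic α-cyclogeranyl phenyl sulfone, {[(2,6,6-trimethylcyclohex-2-en-1-yl)methyl]sulfonyl}benzene | CC1=CCCC(C)(C)C1CS(=O)(=O)c1ccccc1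
F2 | step 7 | (2E,6E)-1-bromo-3,7-dimethyl-9-[(1R)-2,6,6-trimethylcyclohex-2-en-1-yl]nona-2,6-diene | CC1=CCCC(C)(C)[C@H]1CC/C(C)=C/CC/C(C)=C/CBr
F3 | step 8 | 2-[(2E,6E)-3,7-dimethyl-9-[(1R)-2,6,6-trimethylcyclohex-2-en-1-yl]nona-2,6-dien-1-yl]benzene-1,4-diol | CC1=CCCC(C)(C)[C@H]1CC/C(C)=C/CC/C(C)=C/Cc1cc(O)ccc1O
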